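## Retrosynthetic overview

1. Locants: C1 = ester carbon, C2 = α-methyl carbon, C3 and C6 = dioxane carbons (O2 on C3, O1 on C6), C7–C8 = linker, C1'–C6' = cyclohexenone (C1' carries C8, C3' = carbonyl). Target 20 ⇐ dienone 19 (diimide, C7=C8) ⇐ C7 carbinol 17 (elimination; the C8 hydrogens are γ to the C3' carbonyl).
2. Dioxane ring (O1–O2–C3–C4–C5–C6) ⇐ epoxy enoate 15 + H2O2: O1–C6 by opening a C6–C7 oxirane at the methyl-bearing tertiary C6, O2–C3 by 6-exo peroxy-Michael addition to the C2=C3 enoate. Enabling feature: C3 and C6 are 1,4-related, C3 is β to the C1 ester carbonyl and C6 is fully substituted, so H2O2 can bridge two pre-installed electrophilic sites; the oxygen left on C7 is a temporary control element.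
3. 15 ⇐ achiral triene keto ester 14 by Shi epoxidation of its only electron-rich alkene (C6=C7). This is the single reagent-controlled event; C6 (inversion), C3 and C2 (relay) descend from it.
4. 14 ⇐ Suzuki–Miyaura coupling (C7–C8 bond) of alkenylboronate 6 (from pent-4-yn-1-ol 1) with bromomethyl enone 13 (from 2-methylcyclohexane-1,3-dione 7).
5. Ring order: the carbocycle is bought in 7 and only refunctionalised (steps 5–8); a transient oxirane is made in step 10 and opened in step 11, where the 1,2-dioxane is closed as the last ring of the skeleton.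

Key step: step 11

Assumption: the D-fructose-derived Shi ketone is taken to epoxidise the (E)-trisubstituted C6=C7 alkene with its usual facial sense, giving the (R,R)-oxirane; 1, 7 and the named reagents are taken as commercial.

## Route

Step 1
Reactants: 1 pent-4-yn-1-ol
Product: 3 (E)-5-iodo-4-methylpent-4-en-1-ol, via alkenylalane 2 (not isolated)
Conditions: AlMe3 (3 equiv), Cp2ZrCl2 (0.25 equiv), CH2Cl2, 0 °C to rt; then I2, THF, −30 to 0 °C
Reagents that add atoms: trimethylaluminium C[Al](C)C; iodine II
Why: Negishi zirconium-catalysed carboalumination adds CH3 and Al syn across the terminal alkyne with the metal on the terminal carbon, and iodinolysis of the C–Al bond proceeds with retention, so the (E)-2-methylalkenyl iodide should form as one isomer.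

Step 2
Reactants: 3 (E)-5-iodo-4-methylpent-4-en-1-ol
Product: 4 (E)-5-iodo-4-methylpent-4-enal
Conditions: Dess–Martin periodinane, CH2Cl2, 0 °C to rt
Reagents that add atoms: none
Why: Dess–Martin oxidation of a primary alcohol under neutral conditions stops at the aldehyde and leaves the alkenyl iodide untouched.

Step 3
Reactants: 4 (E)-5-iodo-4-methylpent-4-enal
Product: 5 methyl (2E,6E)-7-iodo-2,6-dimethylhepta-2,6-dienoate
Conditions: Ph3P=C(CH3)CO2CH3, CH2Cl2, rt to 40 °C
Reagents that add atoms: methyl 2-(triphenylphosphoranylidene)propanoate COC(=O)C(C)=P(c1ccccc1)(c1ccccc1)c1ccccc1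
Why: Wittig olefination with a stabilised α-methyl ylide is reliably E-selective and gives the tiglate-type enoate that later serves as the Michael acceptor.

Step 4
Reactants: 5 methyl (2E,6E)-7-iodo-2,6-dimethylhepta-2,6-dienoate
Product: 6 methyl (2E,6E)-2,6-dimethyl-7-(4,4,5,5-tetramethyl-1,3,2-dioxaborolan-2-yl)hepta-2,6-dienoate
Conditions: B2pin2, PdCl2(PPh3)2 (3 mol %), PPh3, KOPh, toluene, 50 °C
Reagents that add atoms: bis(pinacolato)diboron CC1(C)OB(OC1(C)C)B1OC(C)(C)C(C)(C)O1
Why: Miyaura borylation of an alkenyl iodide proceeds with retention of alkene geometry and tolerates the enoate ester.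

Step 5
Reactants: 7 2-methylcyclohexane-1,3-dione
Product: 8 3-ethoxy-2-methylcyclohex-2-en-1-one
Conditions: EtOH, TsOH (cat.), toluene, reflux (Dean–Stark)
Reagents that add atoms: ethanol CCO
Why: acid-catalysed enol etherification of the symmetrical 1,3-dione gives the vinylogous ester, driven by azeotropic removal of water.

Step 6
Reactants: 8 3-ethoxy-2-methylcyclohex-2-en-1-one
Product: 10 3-ethoxy-2,6,6-trimethylcyclohex-2-en-1-one, via monomethyl enone 9 (not isolated)
Conditions: LiN(iPr)2, THF, −78 °C, then CH3I; second charge of LiN(iPr)2 then CH3I in the same flask, −78 °C to rt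
Reagents that add atoms: iodomethane CI
Why: Stork–Danheiser kinetic enolisation of a vinylogous ester occurs only at the α′ carbon (C6), so two successive enolate methylations build the gem-dimethyl group there.

Step 7
Reactants: 10 3-ethoxy-2,6,6-trimethylcyclohex-2-en-1-one
Product: 12 2,3,4,4-tetramethylcyclohex-2-en-1-one, via tertiary carbinol 11 (not isolated)
Conditions: CH3Li, Et2O, −78 to 0 °C; then 1 M HCl, rt
Reagents that add atoms: methyllithium [Li]C
Why: Stork–Danheiser sequence: 1,2-addition of the small organolithium to the vinylogous ester carbonyl, then acid hydrolysis and dehydration, transposes the enone and places the new methyl on the β-carbon next to the gem-dimethyl carbon.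

Step 8
Reactants: 12 2,3,4,4-tetramethylcyclohex-2-en-1-one
Product: 13 3-(bromomethyl)-2,4,4-trimethylcyclohex-2-en-1-one
Conditions: NBS (1.05 equiv), AIBN (cat.), PhCF3, 80 °C
Reagents that add atoms: N-bromosuccinimide O=C1CCC(=O)N1Br
Why: Wohl–Ziegler bromination should favour the C3 methyl, because it is the only γ position carrying hydrogen (the ring γ carbon is quaternary) and its radical is delocalised over the whole enone.

Step 9
Reactants: 6 methyl (2E,6E)-2,6-dimethyl-7-(4,4,5,5-tetramethyl-1,3,2-dioxaborolan-2-yl)hepta-2,6-dienoate; 13 3-(bromomethyl)-2,4,4-trimethylcyclohex-2-en-1-one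
Product: 14 methyl (2E,6E)-2,6-dimethyl-8-(2,6,6-trimethyl-3-oxocyclohex-1-en-1-yl)octa-2,6-dienoate
Conditions: Pd(PPh3)4 (5 mol %), CsF, THF, 50 °C
Reagents that add atoms: none
Why: Suzuki–Miyaura alkenyl–allyl coupling: zerovalent palladium inserts into the primary allylic C–Br bond and the alkenyl group is delivered to the unhindered CH2 terminus with retention of the E geometry, giving the skipped diene.

Step 10
Reactants: 14 methyl (2E,6E)-2,6-dimethyl-8-(2,6,6-trimethyl-3-oxocyclohex-1-en-1-yl)octa-2,6-dienoate
Product: 15 methyl (2E)-2-methyl-5-[(2R,3R)-2-methyl-3-[(2,6,6-trimethyl-3-oxocyclohex-1-en-1-yl)methyl]oxiran-2-yl]pent-2-enoate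
Conditions: D-fructose-derived Shi ketone (0.3 equiv), KHSO5 (as Oxone, 2KHSO5·KHSO4·K2SO4), K2CO3, Bu4NHSO4, CH3CN–CH2(OCH3)2–aq. Na2B4O7 buffer (pH 10.5), 0 °C
Reagents that add atoms: potassium peroxymonosulfate [K+].OOS(=O)(=O)[O-]
Why: Shi asymmetric epoxidation: the chiral dioxirane transfers oxygen through a spiro transition state to one face of the (E)-trisubstituted C6=C7 alkene, the only electron-rich alkene present (the enoate and the tetrasubstituted enone are electron-poor), setting the (R,R)-oxirane under catalyst control.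

Step 11
Reactants: 15 methyl (2E)-2-methyl-5-[(2R,3R)-2-methyl-3-[(2,6,6-trimethyl-3-oxocyclohex-1-en-1-yl)methyl]oxiran-2-yl]pent-2-enoate
Product: 17 methyl (2R)-2-[(3S,6S)-6-[(1R)-1-hydroxy-2-(2,6,6-trimethyl-3-oxocyclohex-1-en-1-yl)ethyl]-6-methyl-1,2-dioxan-3-yl]propanoate, via hydroperoxy alcohol 16 (not isolated)
Conditions: H2O2 (anhydrous, in Et2O, 10 equiv), H3PMo12O40 (5 mol %), rt; excess H2O2 washed out (H2O), solvent exchanged; Et2NH (1 equiv), CF3CH2OH, rt
Reagents that add atoms: hydrogen peroxide OO
Why: H3PMo12O40 activates the oxirane and H2O2 opens it at the tertiary, methyl-bearing C6 from the face opposite to the departing oxygen (borderline SN2, inversion), giving β-hydroxy hydroperoxide 16; the amine then ionises only the hydroperoxide (more acidic and more nucleophilic than the C7 alcohol), which adds to C3 of the (E)-enoate, and the ester enolate is protonated by the fluorinated alcohol. Both halves are close-precedent reaction types, namely heteropolyacid-catalysed perhydrolysis of trisubstituted epoxides and the intramolecular peroxy-Michael (oxa-Michael) closure of hydroperoxy enoates to 1,2-dioxane-3-acetates and -propanoates. The dioxane closes in the 6-exo-trig mode (O2 onto C3, C2=C3 exocyclic). C6 is fixed by stereospecific inversion of the catalyst-made oxirane; C3 is relayed from C6 through a chair transition state with the enoate arm at C3 and the α-branched C7 carbinol arm at C6 equatorial and the C6 methyl axial, which puts the propanoate arm cis to the methyl group (3S); C2 is set by protonation of the enolate anti to the new C3–O bond, the usual course of alkoxide additions to α-substituted enoates in protic media, and anti addition across the E alkene gives 2R. The step needs opening at C6 and not C7 (secured by tertiary versus secondary carbon), closure on the enoate and not on the ring enone (whose β-carbon C1' is fully substituted and flanked by the gem-dimethyl carbon) and discrimination of the two chairs (secured by the temporary C7 oxygen, which makes the C6 arm clearly larger than methyl). That oxygen is removed again in steps 12 and 13.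

Step 12
Reactants: 17 methyl (2R)-2-[(3S,6S)-6-[(1R)-1-hydroxy-2-(2,6,6-trimethyl-3-oxocyclohex-1-en-1-yl)ethyl]-6-methyl-1,2-dioxan-3-yl]propanoate
Product: 19 methyl (2R)-2-[(3S,6S)-6-methyl-6-[(E)-2-(2,6,6-trimethyl-3-oxocyclohex-1-en-1-yl)ethenyl]-1,2-dioxan-3-yl]propanoate, via mesylate 18 (not isolated)
Conditions: CH3SO2Cl, Et3N, CH2Cl2, 0 °C; then DBU, 0 °C to rt
Reagents that add atoms: none
Why: the C8 hydrogens are γ to the cyclohexenone carbonyl, so the δ-mesylate should leave by vinylogous E1cB elimination through the extended enolate to give the conjugated (E)-dienone, and no regioisomer is possible because C6 carries no hydrogen.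

Step 13
Reactants: 19 methyl (2R)-2-[(3S,6S)-6-methyl-6-[(E)-2-(2,6,6-trimethyl-3-oxocyclohex-1-en-1-yl)ethenyl]-1,2-dioxan-3-yl]propanoate
Product: 20 methyl diacarnoate A, methyl (2R)-2-[(3S,6R)-6-methyl-6-[2-(2,6,6-trimethyl-3-oxocyclohex-1-en-1-yl)ethyl]-1,2-dioxan-3-yl]propanoate
Conditions: KO2CN=NCO2K, AcOH, CH3OH–CH2Cl2, 0 °C to rt (repeated charges)
Reagents that add atoms: none
Why: diimide reduction transfers H2 in a concerted syn fashion to the disubstituted C7=C8 bond only, leaving the tetrasubstituted C1'=C2' enone and the O–O bond intact (the standard method for unsaturated peroxides), and no stereocentre is touched.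

## Compound list

1 | pent-4-yn-1-ol | C#CCCCO | starting material
2 | dimethylaluminium (E)-5-(dimethylalumanyl)-4-methylpent-4-en-1-olate | C[Al](C)OCCC/C(C)=C/[Al](C)C | intermediate (not isolated)
3 | (E)-5-iodo-4-methylpent-4-en-1-ol | OCCC/C(C)=C/I | intermediate
4 | (E)-5-iodo-4-methylpent-4-enal | O=CCC/C(C)=C/I | intermediate
5 | methyl (2E,6E)-7-iodo-2,6-dimethylhepta-2,6-dienoate | COC(=O)/C(C)=C/CC/C(C)=C/I | intermediate
6 | methyl (2E,6E)-2,6-dimethyl-7-(4,4,5,5-tetramethyl-1,3,2-dioxaborolan-2-yl)hepta-2,6-dienoate | COC(=O)/C(C)=C/CC/C(C)=C/B1OC(C)(C)C(C)(C)O1 | intermediate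
7 | 2-methylcyclohexane-1,3-dione | CC1C(=O)CCCC1=O | starting material
8 | 3-ethoxy-2-methylcyclohex-2-en-1-one | CCOC1=C(C)C(=O)CCC1 | intermediate
9 | 3-ethoxy-2,6-dimethylcyclohex-2-en-1-one (racemic) | CCOC1=C(C)C(=O)C(C)CC1 | intermediate (not isolated)
10 | 3-ethoxy-2,6,6-trimethylcyclohex-2-en-1-one | CCOC1=C(C)C(=O)C(C)(C)CC1 | intermediate
11 | 3-ethoxy-1,2,6,6-tetramethylcyclohex-2-en-1-ol (racemic, lithium alkoxide in the flask) | CCOC1=C(C)C(C)(O)C(C)(C)CC1 | intermediate (not isolated)
12 | 2,3,4,4-tetramethylcyclohex-2-en-1-one | CC1=C(C)C(=O)CCC1(C)C | intermediate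
13 | 3-(bromomethyl)-2,4,4-trimethylcyclohex-2-en-1-one | BrCC1=C(C)C(=O)CCC1(C)C | intermediate
14 | methyl (2E,6E)-2,6-dimethyl-8-(2,6,6-trimethyl-3-oxocyclohex-1-en-1-yl)octa-2,6-dienoate | COC(=O)/C(C)=C/CC/C(C)=C/CC1=C(C)C(=O)CCC1(C)C | intermediate
15 | methyl (2E)-2-methyl-5-[(2R,3R)-2-methyl-3-[(2,6,6-trimethyl-3-oxocyclohex-1-en-1-yl)methyl]oxiran-2-yl]pent-2-enoate | COC(=O)/C(C)=C/CC[C@@]1(C)O[C@@H]1CC2=C(C)C(=O)CCC2(C)C | intermediate
16 | methyl (2E,6S,7R)-6-hydroperoxy-7-hydroxy-2,6-dimethyl-8-(2,6,6-trimethyl-3-oxocyclohex-1-en-1-yl)oct-2-enoate | COC(=O)/C(C)=C/CC[C@](C)(OO)[C@H](O)CC1=C(C)C(=O)CCC1(C)C | intermediate (not isolated)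
17 | methyl (2R)-2-[(3S,6S)-6-[(1R)-1-hydroxy-2-(2,6,6-trimethyl-3-oxocyclohex-1-en-1-yl)ethyl]-6-methyl-1,2-dioxan-3-yl]propanoate | COC(=O)[C@H](C)[C@@H]1CC[C@@](C)([C@H](O)CC2=C(C)C(=O)CCC2(C)C)OO1 | intermediate
18 | methyl (2R)-2-[(3S,6S)-6-[(1R)-1-(methanesulfonyloxy)-2-(2,6,6-trimethyl-3-oxocyclohex-1-en-1-yl)ethyl]-6-methyl-1,2-dioxan-3-yl]propanoate | COC(=O)[C@H](C)[C@@H]1CC[C@@](C)([C@H](OS(C)(=O)=O)CC2=C(C)C(=O)CCC2(C)C)OO1 | intermediate (not isolated)
19 | methyl (2R)-2-[(3S,6S)-6-methyl-6-[(E)-2-(2,6,6-trimethyl-3-oxocyclohex-1-en-1-yl)ethenyl]-1,2-dioxan-3-yl]propanoate | COC(=O)[C@H](C)[C@@H]1CC[C@@](C)(/C=C/C2=C(C)C(=O)CCC2(C)C)OO1 | intermediate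
20 | methyl diacarnoate A, methyl (2R)-2-[(3S,6R)-6-methyl-6-[2-(2,6,6-trimethyl-3-oxocyclohex-1-en-1-yl)ethyl]-1,2-dioxan-3-yl]propanoate | COC(=O)[C@H](C)[C@@H]1CC[C@@](C)(CCC2=C(C)C(=O)CCC2(C)C)OO1 | target

## Summary and risks

Total step count: 13. Longest linear sequence: 9 steps (1 → 20 through steps 1–4 and 9–13; the branch from 7 through steps 5–8 and 9–13 is equally long).

Steps most likely to fail:

**Step 11.** The two chair transition states of the ring closure (C6 methyl axial versus C6 carbinol arm axial) may be discriminated too weakly, so that the C3 epimer forms alongside. Secondary risks are partial ionisation at C6 during the acid-catalysed opening (erosion of configuration) and base-induced fragmentation of the β-hydroxy hydroperoxide. The fallback sets out from 16 and returns at 17. Compound 16 is isolated after the perhydrolysis stage and both oxygen functions are silylated (Et3SiOSO2CF3, 2,6-lutidine, CH2Cl2, −78 °C) to give the bis(triethylsilyl) derivative F1. Et2NH in CF3CH2OH then cleaves only the labile peroxysilane, and the liberated hydroperoxide cyclises while the C7 arm carries a bulky silyl ether. This enlarges the equatorial preference of that arm and blocks alkoxide-driven fragmentation, and should give the silyl ether dioxane F2. HF·pyridine in THF removes the silyl group and rejoins the route at 17.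

**Step 12.** Deprotonation at C2 (retro-Michael opening of the dioxane, with epimerisation on re-closure) or at C3–H (Kornblum–DeLaMare-type cleavage of the O–O bond) may compete with the vinylogous elimination. The fallback sets out from 17 and returns at 19. It replaces the base-mediated pathway by a base-free thermal syn-elimination with the Burgess reagent (benzene, 50 °C). The alcohol is converted into the sulfamate ester salt F3, which is not isolated and should collapse through the only available β-hydrogens (on C8) to 19.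

**Step 8.** Hydrogen abstraction may be unselective between the C3 methyl (wanted), the C2 methyl and C6–H, and over-bromination may occur. The fallback sets out from 10 and returns at 13, and introduces the functionalised carbon by polar chemistry instead of radical C–H bromination. (Methoxymethoxy)methyllithium (from Bu3SnCH2OCH2OCH3 and n-BuLi, THF, −78 °C) adds to the carbonyl of 10 to give the carbinol F4 (not isolated). Aqueous HCl effects the Stork–Danheiser transposition to the acetal-protected enone F5. HCl in CH3OH removes the acetal to give the hydroxymethyl enone F6, and an Appel reaction (CBr4, PPh3, CH2Cl2, 0 °C) converts it into 13.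

## Further compounds

F1 | step 11 | methyl (2E,6S,7R)-2,6-dimethyl-6-(triethylsilylperoxy)-7-(triethylsilyloxy)-8-(2,6,6-trimethyl-3-oxocyclohex-1-en-1-yl)oct-2-enoate | COC(=O)/C(C)=C/CC[C@](C)(OO[Si](CC)(CC)CC)[C@H](O[Si](CC)(CC)CC)CC1=C(C)C(=O)CCC1(C)C
F2 | step 11 | methyl (2R)-2-[(3S,6S)-6-methyl-6-[(1R)-1-(triethylsilyloxy)-2-(2,6,6-trimethyl-3-oxocyclohex-1-en-1-yl)ethyl]-1,2-dioxan-3-yl]propanoate | COC(=O)[C@H](C)[C@@H]1CC[C@@](C)([C@H](O[Si](CC)(CC)CC)CC2=C(C)C(=O)CCC2(C)C)OO1
F3 | step 12 | triethylammonium salt of the N-(methoxycarbonyl)sulfamate ester of 17 | COC(=O)[C@H](C)[C@@H]1CC[C@@](C)([C@H](OS(=O)(=O)[N-]C(=O)OC)CC2=C(C)C(=O)CCC2(C)C)OO1.CC[NH+](CC)CC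
F4 | step 8 | 3-ethoxy-1-[(methoxymethoxy)methyl]-2,6,6-trimethylcyclohex-2-en-1-ol (racemic) | CCOC1=C(C)C(O)(COCOC)C(C)(C)CC1
F5 | step 8 | 3-[(methoxymethoxy)methyl]-2,4,4-trimethylcyclohex-2-en-1-one | COCOCC1=C(C)C(=O)CCC1(C)C
F6 | step 8 | 3-(hydroxymethyl)-2,4,4-trimethylcyclohex-2-en-1-one | OCC1=C(C)C(=O)CCC1(C)C
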